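**Strategy.** Ring B is disconnected at C8–C8a and C4a–C5. With a ketone at C4, ring A becomes a 4-methyl-4-carboxycyclohexa-2,5-dienone whose mirror plane passes through C1 and C4. C8a is then an enone β-carbon and C4a its α-carbon, and this latent symmetry is what the key step exploits. In one rhodium-catalysed operation a glycidol-derived C5–C8 alkenylboronate aldehyde adds to one enone arm and the enolate closes onto the aldehyde. This creates ring B, two C–C bonds and the C1, C8a, C4a and C5 stereocentres. The precursors are an achiral dienone tert-butyl ester and an α-silyloxy aldehyde. The second enone arm survives and later takes up the sec-butyl group through an Ireland–Claisen shift.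

Key step: step 9

Numbering and faces: decalin numbering with C1 = quaternary carbon, C2 = sec-butyl carbon, C3=C4, C4a, C5 = acyloxy carbon, C6 = carbinol carbon, C7, C8 = methyl-bearing carbon, C8a. β is the face of H-4a, the C1 methyl, O-5 and O-6. α is the face of H-8a, the C1 carbonyl carbon, the C2 side chain and the C8 methyl. In this numbering the target is (1S,2S,4aR,5S,6R,8R,8aS) with an (R)-sec-butyl group and a Z-enoic acid.

Remark on the chemistry: a [3,3] shift is suprafacial, so the C4 oxygen must stand on the α face (axial, cis to H-8a). The ring-avoiding transition states put the α-alkyl group of the ester where the target has its methyl, so a propanoate is used and its carboxyl carbon is grown into the ethyl group.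

Assumption: commercial 3-methylglutaconic acid is an E/Z mixture, and both isomers converge on the same cyclic anhydride.

**Step 1**
Reactants: 1 tert-butyl benzoate
Product: 3 tert-butyl 1-methylcyclohexa-2,5-diene-1-carboxylate, via lithium dienolate 2 (not isolated)
Conditions: Li (2.2 equiv), t-BuOH (1 equiv), NH3(l)/THF, −78 °C; MeI (3 equiv), −78 °C → rt
Reagents that add atoms: iodomethane, CI
Why: Birch reduction–alkylation, in which the ester-stabilised dienolate 2 from ipso/para reduction is methylated at its α-carbon, so the quaternary carbon (future C1) and the skipped diene arise together while the tert-butyl ester resists ammonolysis and over-reduction.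

**Step 2**
Reactants: 3 tert-butyl 1-methylcyclohexa-2,5-diene-1-carboxylate
Product: 4 tert-butyl 1-methyl-4-oxocyclohexa-2,5-diene-1-carboxylate (prochiral dienone)
Conditions: Rh2(cap)4 (1 mol %), t-BuOOH (5 equiv), K2CO3 (0.5 equiv), CH2Cl2, rt
Reagents that add atoms: tert-butyl hydroperoxide, CC(C)(C)OO
Why: Radical allylic oxidation, in which the doubly allylic C–H bonds are the weakest in 3, the quaternary carbon blocks aromatisation, and collapse of the mixed peroxide at the central carbon gives the cross-conjugated dienone.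

**Step 3**
Reactants: 5 (S)-glycidol
Product: 6 (R)-pent-4-yne-1,2-diol
Conditions: HC≡CLi·ethylenediamine (3 equiv), DMSO/THF, 0 °C → rt
Reagents that add atoms: lithium acetylide (ethylenediamine complex), [Li]C#C
Why: SN2 epoxide opening by acetylide at the unsubstituted carbon leaves the C–O stereocentre (future C6) untouched, and the Payne shift of glycidol alkoxide is degenerate, so it costs no enantiopurity.

**Step 4**
Reactants: 6 (R)-pent-4-yne-1,2-diol
Product: 7 (R)-4,5-bis(tert-butyldimethylsilyloxy)pent-1-yne
Conditions: TBSCl (2.4 equiv), imidazole (5 equiv), DMF, rt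
Reagents that add atoms: tert-butyldimethylsilyl chloride, CC(C)(C)[Si](C)(C)Cl
Why: Imidazole-promoted silylation protects both hydroxyls in one operation without touching the stereocentre or the alkyne.

**Step 5**
Reactants: 7 (R)-4,5-bis(tert-butyldimethylsilyloxy)pent-1-yne
Product: 9 (R)-2-bromo-4,5-bis(tert-butyldimethylsilyloxy)pent-1-ene, via bromoalkenylborane 8 (not isolated)
Conditions: B-bromo-9-BBN (1.3 equiv), CH2Cl2, 0 °C; AcOH, 0 °C → rt
Reagents that add atoms: B-bromo-9-borabicyclo[3.3.1]nonane, BrB1C2CCCC1CCC2
Why: Haloboration–protodeboronation, in which B–Br adds syn to the terminal alkyne with bromine at the internal carbon and acetic acid cleaves the alkenyl C–B bond with retention, which fixes the Markovnikov regiochemistry and spares silyl ethers at 0 °C.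

**Step 6**
Reactants: 9 (R)-2-bromo-4,5-bis(tert-butyldimethylsilyloxy)pent-1-ene
Product: 10 (R)-2-[4,5-bis(tert-butyldimethylsilyloxy)pent-1-en-2-yl]-4,4,5,5-tetramethyl-1,3,2-dioxaborolane
Conditions: B2pin2 (1.1 equiv), PdCl2(PPh3)2 (3 mol %), PPh3 (6 mol %), PhOK (1.5 equiv), toluene, 50 °C
Reagents that add atoms: bis(pinacolato)diboron, CC1(C)OB(OC1(C)C)B1OC(C)(C)C(C)(C)O1
Why: Miyaura borylation (oxidative addition of the alkenyl bromide, phenoxide-assisted transmetalation, reductive elimination) puts boron exactly on the future C8.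

**Step 7**
Reactants: 10 bis-silyl alkenylboronate
Product: 11 (R)-2-(tert-butyldimethylsilyloxy)-4-(4,4,5,5-tetramethyl-1,3,2-dioxaborolan-2-yl)pent-4-en-1-ol
Conditions: CSA (0.1 equiv), MeOH/CH2Cl2 1:1, 0 °C
Reagents that add atoms: none
Why: Acid-catalysed methanolysis discriminates on steric grounds, so the primary silyl ether is lost much faster than the secondary one, and the acidic medium excludes 1,2-silyl migration and leaves the pinacol boronate intact.

**Step 8**
Reactants: 11 primary alcohol
Product: 12 (R)-2-(tert-butyldimethylsilyloxy)-4-(4,4,5,5-tetramethyl-1,3,2-dioxaborolan-2-yl)pent-4-enal (C5–C8 boronate aldehyde)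
Conditions: Dess–Martin periodinane (1.3 equiv), pyridine (3 equiv), CH2Cl2, 0 °C → rt
Reagents that add atoms: none
Why: Dess–Martin oxidation runs under buffered, non-basic conditions, so the α-silyloxy stereocentre is not epimerised and the C–B bond, which peroxide oxidants would attack, survives.

**Step 9**
Reactants: 4 prochiral dienone; 12 boronate aldehyde
Product: 14 trans-fused hydroxy enone: tert-butyl 5β-hydroxy-1β-methyl-8-methylidene-4-oxo-6β-(tert-butyldimethylsilyloxy)-1,4,4a,5,6,7,8,8a-octahydronaphthalene-1α-carboxylate (H-4a β; H-8a α), via rhodium enolate 13 (not isolated)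
Conditions: [RhCl(C2H4)2]2 (2.5 mol %), (R,R)-Ph-bod* (5.5 mol %), aq KOH (10 mol %), 4 (1.3 equiv), 12 added over 4 h, 1,4-dioxane/H2O 20:1, 30 °C
Reagents that add atoms: none
Why: Proposed new method: hydroxorhodium transmetalates with 12 to an alkenylrhodium that inserts one enantiotopic C=C of 4 at C8a (bond C8–C8a), the oxa-π-allylrhodium enolate 13 then attacks the tethered aldehyde through C4a (bond C4a–C5) faster than the little water present can protonate it, and hydrolysis of the rhodium aldolate regenerates Rh–OH. The closest known reaction types are the Hayashi–Miyaura addition, rhodium-catalysed conjugate addition–aldol cyclisations of enones tethered to a carbonyl group with an external boronic acid, annulations with 2-formylarylboronic acids and catalytic desymmetrisations of 4,4-disubstituted cyclohexadienones; new is the union of an aliphatic reagent carrying both the alkenylboron and the aldol acceptor with a prochiral dienone. Ring B closes by a 6-(enolexo)-exo-trig aldol. C8a is set by the chiral diene (the series that gives (R)-3-phenylcyclohexanone from cyclohexenone), C1 by insertion on the methyl-bearing face anti to the bulkier tert-butoxycarbonyl group, so that ligand and ester together single out one arm, while C4a and C5 equilibrate through enolisation and retro-aldol/aldol to the trans-fused chair with an equatorial C5–OH hydrogen-bonded to the C4 carbonyl beside the preset C6 centre. The step needs 1,4- before 1,2-addition, one addition only, and an intact 4-pentenal unit: the cross-conjugated dienone is the best acceptor present and is kept in excess by slow addition of 12, the remaining enone is less electrophilic and more crowded, a diene ligand avoids the hydroacylation and decarbonylation that phosphine–rhodium(I) complexes inflict on 4-pentenals, and near-neutral conditions at 30 °C preserve the α-silyloxy stereocentre. Dehydration is slow because the equatorial C5–O bond lies near the nodal plane of the C4–C4a enolate.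

**Step 10**
Reactants: 14 trans-fused hydroxy enone
Product: 15 4α,5β-diol: tert-butyl 4α,5β-dihydroxy-1β-methyl-8-methylidene-6β-(tert-butyldimethylsilyloxy)-1,4,4a,5,6,7,8,8a-octahydronaphthalene-1α-carboxylate
Conditions: Me4NBH(OAc)3 (6 equiv), MeCN/AcOH 1:1, −30 °C
Reagents that add atoms: none
Why: Saksena–Evans directed reduction, in which the C5 hydroxyl exchanges an acetate on boron and hydride is delivered through a chair-like six-membered transition state to the β face of C4, giving with 1,2-selectivity the 1,3-anti diol, that is the axial 4α-alcohol cis to H-8a that an external hydride (axial attack) would not give.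

**Step 11**
Reactants: 15 4α,5β-diol
Product: 16 8α-methyl diol: tert-butyl 4α,5β-dihydroxy-1β,8α-dimethyl-6β-(tert-butyldimethylsilyloxy)-1,4,4a,5,6,7,8,8a-octahydronaphthalene-1α-carboxylate
Conditions: Mn(dpm)3 (10 mol %), PhSiH3 (1.5 equiv), t-BuOOH (1.5 equiv), i-PrOH, rt
Reagents that add atoms: none
Why: Metal-hydride hydrogen-atom-transfer hydrogenation (Mukaiyama type), run only after the enone is gone, adds H• to the terminal carbon of the 1,1-disubstituted alkene far faster than to the 1,2-disubstituted C2=C3 bond, and the tertiary C8 radical takes its second hydrogen axially to give the favoured equatorial 8α-methyl, because an axial methyl would be syn-axial to both the C1 methyl and the C6 silyloxy group.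

**Step 12**
Reactants: 16 8α-methyl diol
Product: 17 4α,5β-bis(propanoate) of 16
Conditions: (EtCO)2O (5 equiv), Et3N, DMAP (0.3 equiv), CH2Cl2, rt
Reagents that add atoms: propanoic anhydride, CCC(=O)OC(=O)CC
Why: DMAP-catalysed acylation esterifies both secondary alcohols, which removes any need to tell them apart, since the C4 ester is the Claisen partner and the C5 ester serves as protecting group.

**Step 13**
Reactants: 17 4α,5β-bis(propanoate)
Product: 20 (S)-2-[1α-(tert-butoxycarbonyl)-1β,8α-dimethyl-5β-propanoyloxy-6β-(tert-butyldimethylsilyloxy)-1,2,4a,5,6,7,8,8a-octahydronaphthalen-2α-yl]propanoic acid, via bis(silyl ketene acetal) 18 (not isolated), via silyl ester 19 (not isolated)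
Conditions: LDA (3 equiv), THF/DMPU 4:1, −78 °C; TBSCl (3.5 equiv), −78 °C → rt, then 65 °C; 1 M HCl/THF, 0 °C
Reagents that add atoms: none
Why: Ireland–Claisen rearrangement, in which the rigid trans-decalin holds the C4–O bond axial so that the suprafacial [3,3] shift forms the C2–C bond on the α face (anti to the axial C1 methyl) and moves the alkene to C3=C4; the boat transition state of the (Z)- and the chair transition state of the (E)-ketene acetal both turn the α-methyl away from C1 and so converge on the (S)-acid whose CO2H stands where the ethyl group is needed, while the C5 ketene acetal, lacking an allyl partner, returns to the propanoate on acidic work-up.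

**Step 14**
Reactants: 20 Claisen acid
Product: 22 diol: tert-butyl 5β-hydroxy-2α-[(S)-1-hydroxypropan-2-yl]-1β,8α-dimethyl-6β-(tert-butyldimethylsilyloxy)-1,2,4a,5,6,7,8,8a-octahydronaphthalene-1α-carboxylate, via mixed anhydride 21 (not isolated)
Conditions: i-BuOCOCl (1.2 equiv), N-methylmorpholine (1.3 equiv), THF, −15 °C; LiBH4 (6 equiv), THF, 0 °C → rt
Reagents that add atoms: none
Why: Mixed carbonic anhydride activation followed by borohydride reduction, in which LiBH4 reduces the activated carboxyl and the unhindered C5 propanoate but not the neopentyl tert-butyl ester or the alkene, and the boron alkoxide formed at C5 does not trigger silyl migration.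

**Step 15**
Reactants: 22 diol
Product: 23 primary tosylate of 22 (C5–OH free)
Conditions: TsCl (1.3 equiv), pyridine, 0 °C
Reagents that add atoms: 4-toluenesulfonyl chloride, Cc1ccc(cc1)S(=O)(=O)Cl
Why: Sulfonylation is governed by sterics, so the primary alcohol reacts and the crowded secondary C5 hydroxyl between C4a and the axial silyl ether stays free.

**Step 16**
Reactants: 23 primary tosylate
Product: 24 tert-butyl 2α-[(R)-butan-2-yl]-5β-hydroxy-1β,8α-dimethyl-6β-(tert-butyldimethylsilyloxy)-1,2,4a,5,6,7,8,8a-octahydronaphthalene-1α-carboxylate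
Conditions: Me2CuLi (6 equiv, from CuI and MeLi), Et2O, −30 → 0 °C
Reagents that add atoms: lithium dimethylcuprate, [Li+].C[Cu-]C
Why: Gilman cuprate SN2 displacement of the primary tosylate adds the missing methyl carbon and completes the (R)-sec-butyl group without touching its stereocentre, the tert-butyl ester being inert and the low temperature keeping the C5 alkoxide from taking over the neighbouring silyl group.

**Step 17**
Reactants: 24 sec-butyl hydroxy ester
Product: 26 2α-[(R)-butan-2-yl]-1β,8α-dimethyl-5β-(triethylsilyloxy)-6β-(tert-butyldimethylsilyloxy)-1,2,4a,5,6,7,8,8a-octahydronaphthalene-1α-carboxylic acid, via triethylsilyl ester 25 (not isolated)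
Conditions: TESOTf (4 equiv), 2,6-lutidine (6 equiv), CH2Cl2, 0 °C → rt; pH 7 buffer/THF
Reagents that add atoms: triethylsilyl trifluoromethanesulfonate, CC[Si](CC)(CC)OS(=O)(=O)C(F)(F)F
Why: Silyl triflate/lutidine chemistry does two jobs at once, silylating the C5 hydroxyl and, by O-silylation of the ester carbonyl and loss of isobutene, converting the tert-butyl ester into silyl ester 25, which hydrolyses on work-up, all under buffered conditions that spare the TBS ether and avoid acid-induced lactonisation onto C3=C4.

**Step 18**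
Reactants: 26 C1 carboxylic acid
Product: 28 methyl ketone: 1α-acetyl analogue of 26, via dilithium gem-diolate 27 (not isolated)
Conditions: MeLi (5 equiv), Et2O, 0 °C → rt; inverse quench into ice-water
Reagents that add atoms: methyllithium, [Li]C
Why: Methyl ketone synthesis from a carboxylic acid and methyllithium, in which the lithium carboxylate accepts one MeLi to give the stable gem-diolate 27 that cannot collapse before the quench, so only one methyl group enters at a carbonyl that has no α-hydrogen.

**Step 19**
Reactants: 28 methyl ketone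
Product: 30 β-hydroxy ketone: 1α-(3-hydroxypropanoyl) analogue of 28, via lithium enolate 29 (not isolated)
Conditions: LDA (1.3 equiv), THF, −78 °C; CH2O (gas, from cracked paraformaldehyde), −78 → −40 °C; AcOH/THF quench
Reagents that add atoms: formaldehyde, C=O
Why: Crossed aldol hydroxymethylation of a lithium enolate, in which the ketone can enolise only towards its methyl group because C1 is quaternary, and monomeric formaldehyde is a small, non-enolisable acceptor that reacts at low temperature, where the aldolate neither eliminates nor reverts.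

**Step 20**
Reactants: 30 β-hydroxy ketone
Product: 31 primary tert-butyldiphenylsilyl ether of 30
Conditions: TBDPSCl (1.2 equiv), imidazole (2.5 equiv), CH2Cl2, 0 °C → rt
Reagents that add atoms: tert-butyldiphenylsilyl chloride, CC(C)(C)[Si](Cl)(c1ccccc1)c1ccccc1
Why: Imidazole-promoted silylation of the only free hydroxyl masks it for the C5 acylation with a group far more acid-stable than the triethylsilyl ether.

**Step 21**
Reactants: 31 tris-silyl ether
Product: 32 C5 alcohol (5β-OH free; 6β-OTBS and primary OTBDPS kept)
Conditions: PPTS (0.2 equiv), MeOH/CH2Cl2 1:1, 0 °C → rt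
Reagents that add atoms: none
Why: Acid-catalysed methanolysis follows the stability order TES << TBS << TBDPS, so only the C5 oxygen is released, and the acidic medium prevents migration of the C6 silyl group.

**Step 22**
Reactants: 33 3-methylglutaconic acid (E/Z mixture)
Product: 34 3-methylglutaconic anhydride (4-methyl-2H-pyran-2,6(3H)-dione)
Conditions: Ac2O (3 equiv), 70 °C; evaporation
Reagents that add atoms: none
Why: Dehydrative cyclisation with acetic anhydride, in which only the Z-diacid can close the six-membered anhydride and the E-isomer is drained into it through reversible enolisation of the mixed anhydrides, so the ring stores the Z geometry.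

**Step 23**
Reactants: 32 C5 alcohol; 34 3-methylglutaconic anhydride
Product: 35 C5 (Z)-4-carboxy-3-methylbut-3-enoate of 32 (bis-silyl-protected target)
Conditions: 34 (3 equiv), DMAP (0.2 equiv), pyridine (2 equiv), CH2Cl2, 0 °C → rt
Reagents that add atoms: none
Why: Nucleophile-catalysed alcoholysis of a cyclic anhydride, in which the C5 alcohol opens 34 at the non-conjugated, more electrophilic CH2–C=O carbonyl (the alternative vinylketene pathway delivers the same carbonyl), releasing the conjugated acid with the Z geometry fixed by the ring.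

**Step 24**
Reactants: 35 bis-silyl-protected target
Product: 36 tandyukisin C
Conditions: HF·pyridine, THF, 0 °C → rt
Reagents that add atoms: none
Why: Fluoride-mediated desilylation under mildly acidic conditions removes both silyl ethers without base, so acyl migration from O-5 to O-6, β-elimination of the hydroxy ketone and Z/E isomerisation of the enoic acid are avoided.

**Compound list**

1 | tert-butyl benzoate | CC(C)(C)OC(=O)c1ccccc1 | starting material
2 | lithium dienolate from Birch reduction of 1 | CC(C)(C)OC(O[Li])=C1C=CCC=C1 | intermediate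
3 | tert-butyl 1-methylcyclohexa-2,5-diene-1-carboxylate | CC(C)(C)OC(=O)C1(C)C=CCC=C1 | intermediate
4 | tert-butyl 1-methyl-4-oxocyclohexa-2,5-diene-1-carboxylate | CC(C)(C)OC(=O)C1(C)C=CC(=O)C=C1 | intermediate
5 | (S)-glycidol | OC[C@H]1CO1 | starting material
6 | (R)-pent-4-yne-1,2-diol | OC[C@H](O)CC#C | intermediate
7 | (R)-4,5-bis(tert-butyldimethylsilyloxy)pent-1-yne | CC(C)(C)[Si](C)(C)OC[C@H](O[Si](C)(C)C(C)(C)C)CC#C | intermediate
8 | (R,Z)-9-[2-bromo-4,5-bis(tert-butyldimethylsilyloxy)pent-1-enyl]-9-BBN | CC(C)(C)[Si](C)(C)OC[C@H](O[Si](C)(C)C(C)(C)C)C/C(Br)=C/B1C2CCCC1CCC2 | intermediate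
9 | (R)-2-bromo-4,5-bis(tert-butyldimethylsilyloxy)pent-1-ene | CC(C)(C)[Si](C)(C)OC[C@H](O[Si](C)(C)C(C)(C)C)CC(Br)=C | intermediate
10 | (R)-2-[4,5-bis(tert-butyldimethylsilyloxy)pent-1-en-2-yl]pinacolborane | CC(C)(C)[Si](C)(C)OC[C@H](O[Si](C)(C)C(C)(C)C)CC(=C)B1OC(C)(C)C(C)(C)O1 | intermediate
11 | (R)-2-(tert-butyldimethylsilyloxy)-4-(pinacolboryl)pent-4-en-1-ol | OC[C@H](O[Si](C)(C)C(C)(C)C)CC(=C)B1OC(C)(C)C(C)(C)O1 | intermediate
12 | (R)-2-(tert-butyldimethylsilyloxy)-4-(pinacolboryl)pent-4-enal | O=C[C@H](O[Si](C)(C)C(C)(C)C)CC(=C)B1OC(C)(C)C(C)(C)O1 | intermediate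
13 | rhodium enolate after C8–C8a bond formation (diene ligand omitted) | [Rh]OC1=C[C@H](C(=C)C[C@@H](O[Si](C)(C)C(C)(C)C)C=O)[C@@](C)(C(=O)OC(C)(C)C)C=C1 | intermediate
14 | trans-fused 5β-hydroxy-8-methylidene enone (key-step product) | O=C1C=C[C@](C)(C(=O)OC(C)(C)C)[C@H]2C(=C)C[C@@H](O[Si](C)(C)C(C)(C)C)[C@@H](O)[C@H]12 | intermediate
15 | 4α,5β-diol with 8-methylidene | O[C@@H]1C=C[C@](C)(C(=O)OC(C)(C)C)[C@H]2C(=C)C[C@@H](O[Si](C)(C)C(C)(C)C)[C@@H](O)[C@H]12 | intermediate
16 | 4α,5β-diol with 8α-methyl | O[C@@H]1C=C[C@](C)(C(=O)OC(C)(C)C)[C@H]2[C@H](C)C[C@@H](O[Si](C)(C)C(C)(C)C)[C@@H](O)[C@H]12 | intermediate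
17 | 4α,5β-bis(propanoate) | CCC(=O)O[C@@H]1C=C[C@](C)(C(=O)OC(C)(C)C)[C@H]2[C@H](C)C[C@@H](O[Si](C)(C)C(C)(C)C)[C@@H](OC(=O)CC)[C@H]12 | intermediate
18 | bis[(Z)-silyl ketene acetal] of 17 | C/C=C(\O[Si](C)(C)C(C)(C)C)O[C@@H]1C=C[C@](C)(C(=O)OC(C)(C)C)[C@H]2[C@H](C)C[C@@H](O[Si](C)(C)C(C)(C)C)[C@@H](O/C(O[Si](C)(C)C(C)(C)C)=C/C)[C@H]12 | intermediate
19 | rearranged TBS ester still carrying the C5 ketene acetal | CC(C)(C)[Si](C)(C)OC(=O)[C@@H](C)[C@H]1C=C[C@H]2[C@H](O/C(O[Si](C)(C)C(C)(C)C)=C/C)[C@H](O[Si](C)(C)C(C)(C)C)C[C@@H](C)[C@@H]2[C@@]1(C)C(=O)OC(C)(C)C | intermediate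
20 | Claisen acid, (S)-2-(decalin-2α-yl)propanoic acid with C3=C4 | OC(=O)[C@@H](C)[C@H]1C=C[C@H]2[C@H](OC(=O)CC)[C@H](O[Si](C)(C)C(C)(C)C)C[C@@H](C)[C@@H]2[C@@]1(C)C(=O)OC(C)(C)C | intermediate
21 | isobutyl carbonic mixed anhydride of 20 | CC(C)COC(=O)OC(=O)[C@@H](C)[C@H]1C=C[C@H]2[C@H](OC(=O)CC)[C@H](O[Si](C)(C)C(C)(C)C)C[C@@H](C)[C@@H]2[C@@]1(C)C(=O)OC(C)(C)C | intermediate
22 | diol (side-chain CH2OH and 5β-OH) | OC[C@@H](C)[C@H]1C=C[C@H]2[C@H](O)[C@H](O[Si](C)(C)C(C)(C)C)C[C@@H](C)[C@@H]2[C@@]1(C)C(=O)OC(C)(C)C | intermediate
23 | primary tosylate | Cc3ccc(cc3)S(=O)(=O)OC[C@@H](C)[C@H]1C=C[C@H]2[C@H](O)[C@H](O[Si](C)(C)C(C)(C)C)C[C@@H](C)[C@@H]2[C@@]1(C)C(=O)OC(C)(C)C | intermediate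
24 | (R)-sec-butyl hydroxy tert-butyl ester | CC[C@@H](C)[C@H]1C=C[C@H]2[C@H](O)[C@H](O[Si](C)(C)C(C)(C)C)C[C@@H](C)[C@@H]2[C@@]1(C)C(=O)OC(C)(C)C | intermediate
25 | 5β-OTES triethylsilyl ester | CC[C@@H](C)[C@H]1C=C[C@H]2[C@H](O[Si](CC)(CC)CC)[C@H](O[Si](C)(C)C(C)(C)C)C[C@@H](C)[C@@H]2[C@@]1(C)C(=O)O[Si](CC)(CC)CC | intermediate
26 | 5β-OTES C1 carboxylic acid | CC[C@@H](C)[C@H]1C=C[C@H]2[C@H](O[Si](CC)(CC)CC)[C@H](O[Si](C)(C)C(C)(C)C)C[C@@H](C)[C@@H]2[C@@]1(C)C(=O)O | intermediate
27 | dilithium gem-diolate | CC[C@@H](C)[C@H]1C=C[C@H]2[C@H](O[Si](CC)(CC)CC)[C@H](O[Si](C)(C)C(C)(C)C)C[C@@H](C)[C@@H]2[C@@]1(C)C(C)(O[Li])O[Li] | intermediate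
28 | C1 methyl ketone | CC[C@@H](C)[C@H]1C=C[C@H]2[C@H](O[Si](CC)(CC)CC)[C@H](O[Si](C)(C)C(C)(C)C)C[C@@H](C)[C@@H]2[C@@]1(C)C(C)=O | intermediate
29 | lithium enolate of 28 | CC[C@@H](C)[C@H]1C=C[C@H]2[C@H](O[Si](CC)(CC)CC)[C@H](O[Si](C)(C)C(C)(C)C)C[C@@H](C)[C@@H]2[C@@]1(C)C(=C)O[Li] | intermediate
30 | 3-hydroxypropanoyl ketone | CC[C@@H](C)[C@H]1C=C[C@H]2[C@H](O[Si](CC)(CC)CC)[C@H](O[Si](C)(C)C(C)(C)C)C[C@@H](C)[C@@H]2[C@@]1(C)C(=O)CCO | intermediate
31 | primary TBDPS ether | CC[C@@H](C)[C@H]1C=C[C@H]2[C@H](O[Si](CC)(CC)CC)[C@H](O[Si](C)(C)C(C)(C)C)C[C@@H](C)[C@@H]2[C@@]1(C)C(=O)CCO[Si](c3ccccc3)(c3ccccc3)C(C)(C)C | intermediate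
32 | C5 alcohol | CC[C@@H](C)[C@H]1C=C[C@H]2[C@H](O)[C@H](O[Si](C)(C)C(C)(C)C)C[C@@H](C)[C@@H]2[C@@]1(C)C(=O)CCO[Si](c3ccccc3)(c3ccccc3)C(C)(C)C | intermediate
33 | 3-methylglutaconic acid (E/Z mixture) | CC(CC(=O)O)=CC(=O)O | starting material
34 | 3-methylglutaconic anhydride | CC1=CC(=O)OC(=O)C1 | intermediate
35 | bis-silyl-protected tandyukisin C | CC[C@@H](C)[C@H]1C=C[C@H]2[C@H](OC(=O)C/C(C)=C\C(=O)O)[C@H](O[Si](C)(C)C(C)(C)C)C[C@@H](C)[C@@H]2[C@@]1(C)C(=O)CCO[Si](c3ccccc3)(c3ccccc3)C(C)(C)C | intermediate
36 | tandyukisin C | CC[C@@H](C)[C@H]1C=C[C@H]2[C@H](OC(=O)C/C(C)=C\C(=O)O)[C@H](O)C[C@@H](C)[C@@H]2[C@@]1(C)C(=O)CCO | target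

**Step count**

- Total step count: 24.
- Longest linear sequence: 21 steps, from (S)-glycidol through steps 3–21, 23 and 24.

**Steps most likely to fail**

1. Step 9 (new method).
   - What may go wrong: insertion at a β-carbon next to the quaternary centre may be slow. The enolate may be protonated before the ring closes. Discrimination between the methyl and the ester face may be weak. Convergence at C4a and C5 may stay incomplete or be overtaken by dehydration. The pentenal unit may be consumed by hydroacylation.
   - Fallback (stepwise, known chemistry): it sets out from 4 and 10.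
     - A Hayashi–Miyaura addition with the same catalyst in dioxane/H2O 10:1, where the enolate is simply protonated, should give the desymmetrised enone bis-silyl ether F1.
     - Selective methanolysis (CSA, MeOH) should give the primary alcohol F2, and Dess–Martin oxidation the keto aldehyde F3.
     - An amine-mediated intramolecular aldol under equilibrating conditions (catalytic DBU, CH2Cl2, 0 °C), in which only C4a can enolise, comes back to the route at 14.

2. Step 13.
   - What may go wrong: the [3,3] shift may be sluggish because the new bond forms beside C1. Double enolisation may be incomplete. Chair/boat crossover may erode control of the side-chain stereocentre.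
   - Fallback: it sets out from 16. An Eschenmoser–Claisen rearrangement of the free 4α-allylic alcohol uses N,N-dimethylpropanamide dimethyl acetal (xylene, 140 °C). It needs no strong base and passes through a geometrically defined ketene N,O-acetal whose methyl group is cis to the allylic oxygen, with a chair transition state and the same sense. It should give the dimethylamide F4. Reduction with lithium amidotrihydroborate (THF, rt) comes back to the route at 22, so steps 12–14 are bypassed.

3. Step 18.
   - What may go wrong: addition of methyllithium to the very crowded lithium carboxylate may stall, or over-addition may occur during the quench.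
   - Fallback: it sets out from 26. 1-Chloro-N,N,2-trimethylprop-1-en-1-amine (CH2Cl2, 0 °C → rt, neutral) should give the acid chloride F5. Acylation of Me2CuLi (Et2O, −78 °C) by this far more electrophilic carbonyl comes back to the route at 28.

**Further compounds**

F1 | step 9 | desymmetrised enone bis-silyl ether (C8a-alkenylated, C4a still CH2) | O=C1C[C@H](C(=C)C[C@@H](O[Si](C)(C)C(C)(C)C)CO[Si](C)(C)C(C)(C)C)[C@@](C)(C(=O)OC(C)(C)C)C=C1
F2 | step 9 | primary alcohol from F1 | O=C1C[C@H](C(=C)C[C@@H](O[Si](C)(C)C(C)(C)C)CO)[C@@](C)(C(=O)OC(C)(C)C)C=C1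
F3 | step 9 | keto aldehyde from F2 | O=C1C[C@H](C(=C)C[C@@H](O[Si](C)(C)C(C)(C)C)C=O)[C@@](C)(C(=O)OC(C)(C)C)C=C1
F4 | step 13 | (S)-N,N-dimethyl-2-(decalin-2α-yl)propanamide with free 5β-OH | CN(C)C(=O)[C@@H](C)[C@H]1C=C[C@H]2[C@H](O)[C@H](O[Si](C)(C)C(C)(C)C)C[C@@H](C)[C@@H]2[C@@]1(C)C(=O)OC(C)(C)C
F5 | step 18 | C1 acid chloride of 26 | CC[C@@H](C)[C@H]1C=C[C@H]2[C@H](O[Si](CC)(CC)CC)[C@H](O[Si](C)(C)C(C)(C)C)C[C@@H](C)[C@@H]2[C@@]1(C)C(=O)Cl
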